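**Retrosynthetic overview**
- The target comes from a racemic α-bromoketone by a catalyst-controlled ketone reduction, which sets C3 and at the same time sorts the enantiomers.
- The α-bromoketone comes from an achiral spirodienone by conjugate methylation of one of its two equivalent enone arms (C5 gem-dimethyl, C6 becomes stereogenic), followed by C4 bromination.
- The spirodienone comes from an anisole carrying a gem-dibromocyclopropane: silver-triggered opening to a 2-bromoallyl cation and ipso attack of the arene dearomatise ring A, close ring B and create the spiro carbon and the vinyl bromide in one step.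
- The cyclisation precursor is assembled from 3,5-dimethylanisole, 4-bromo-2-methylbut-1-ene and bromoform.
- Ring A is the benzene ring of the feedstock; ring B is formed second. The dienone's two arms differ only through distant ring B, so no face-selective reagent can choose between them; the absolute configuration is therefore fixed in the last step.

Assumption: spiro compounds are numbered C1–C5 = ring A (C1 = CMe=, C3 = carbinol/carbonyl carbon, C4 = CHBr, C5 = CMe2), C6 = spiro carbon, C7–C11 = ring B (C7 = CH2 next to C8–Br, C9 = CMe), so the target is (3S,4S,6S)-4,8-dibromo-1,5,5,9-tetramethylspiro[5.5]undeca-1,8-dien-3-ol (OH trans to Br, Br cis to C7); racemic intermediates are drawn as the enantiomer that leads to it.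

**Step 1**
Reactants: 1 3,5-dimethylanisole
Product: 2 4-bromo-3,5-dimethylanisole (2-bromo-5-methoxy-1,3-dimethylbenzene)
Conditions: NBS (1.05 equiv), MeCN, 0 °C → rt
Reagents that add atoms: N-bromosuccinimide, O=C1CCC(=O)N1Br
Why: Electrophilic aromatic bromination; the carbon para to OMe, further activated by the two flanking methyls, is the most nucleophilic site of 1 and NBS in MeCN is para-selective for anisoles, so no stereochemical issue arises.

**Step 2**
Reactants: 2 4-bromo-3,5-dimethylanisole; 3 4-bromo-2-methylbut-1-ene
Product: 5 5-methoxy-1,3-dimethyl-2-(3-methylbut-3-en-1-yl)benzene, via (4-methoxy-2,6-dimethylphenyl)magnesium bromide 4 (not isolated)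
Conditions: Mg, THF, reflux; then 3, Li2CuCl4 (5 mol%), N-methylpyrrolidone (4 equiv), 0 °C → rt
Reagents that add atoms: none
Why: Copper-catalysed Kochi-type cross-coupling of an aryl Grignard reagent with a primary alkyl bromide; the bond forms at an unhindered primary carbon, so the two ortho methyls of 4 are tolerated, and no stereocentre is involved.

**Step 3**
Reactants: 5 5-methoxy-1,3-dimethyl-2-(3-methylbut-3-en-1-yl)benzene
Product: 6 2-[2-(2,2-dibromo-1-methylcyclopropyl)ethyl]-5-methoxy-1,3-dimethylbenzene (racemic)
Conditions: CHBr3 (3 equiv), 50% aq. NaOH, benzyltriethylammonium chloride (5 mol%), CH2Cl2, 0 °C → rt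
Reagents that add atoms: bromoform, BrC(Br)Br
Why: Makosza phase-transfer dibromocarbene [2+1] cycloaddition to the only alkene of 5, an electron-rich 1,1-disubstituted one (the anisole ring is inert to the carbene); the cyclopropane stereocentre forms racemic and is erased in step 4.

**Step 4**
Reactants: 6 2-[2-(2,2-dibromo-1-methylcyclopropyl)ethyl]-5-methoxy-1,3-dimethylbenzene
Product: 9 8-bromo-1,5,9-trimethylspiro[5.5]undeca-1,4,8-trien-3-one, via 2-bromoallyl cation 7 (not isolated), via spiro oxocarbenium ion 8 (not isolated)
Conditions: AgBF4 (1.5 equiv), CH2Cl2/(CF3)2CHOH (4:1, 0.01 M), 0 → 25 °C; then aq. NaHCO3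
Reagents that add atoms: water, O
Why: Proposed new method: AgBF4 removes one bromide while the cyclopropane opens in a disrotatory electrocyclic manner to the tertiary 2-bromoallyl cation 7, whose CH2 terminus (future C7) is attacked through a six-membered transition state by the arene carbon para to OMe (both ortho positions carry methyls, which blocks ordinary Friedel–Crafts closure and any later dienone–phenol shift) to give the methoxy-stabilised spiro cation 8, and water then converts 8 into dienone 9 with loss of methanol, so that dearomatisation of ring A, closure of ring B, the spiro carbon C6 and the C8(Br)=C9(Me) unit all arise in one step; cations born with the tether turned outward can still cyclise after rotation about the weak C8–C9 bond or reversible capture at C9 by the fluorinated alcohol; no stereocentre forms because ring A of 9 is symmetric; the closest known reaction types are the silver-promoted opening of gem-dibromocyclopropanes with trapping of the 2-bromoallyl cation by a tethered arene, and the ipso-halocyclisation of para-methoxyaryl alkynes to spirotrienones with loss of the O-methyl group.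

**Step 5**
Reactants: 9 8-bromo-1,5,9-trimethylspiro[5.5]undeca-1,4,8-trien-3-one
Product: 12 (4S*,6S*)-4,8-dibromo-1,5,5,9-tetramethylspiro[5.5]undeca-1,8-dien-3-one (racemic), via trimethylsilyl enol ether 10 (not isolated), via C4-epimeric bromoketone 11 (not isolated)
Conditions: Me2CuLi (from MeLi and CuBr·SMe2, 2.5 equiv), Me3SiCl (5 equiv), THF, −78 → −30 °C; pentane, filter; NBS (1.05 equiv), THF, −78 °C; then 1,8-diazabicyclo[5.4.0]undec-7-ene (10 mol%), CH2Cl2, 0 °C → rt
Reagents that add atoms: methyllithium, [Li]C; N-bromosuccinimide, O=C1CCC(=O)N1Br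
Why: Me3SiCl-accelerated conjugate addition of a Gilman cuprate to one of the two equivalent β-methyl enone arms breaks the symmetry of 9 (C5 becomes gem-dimethyl and C6 stereogenic, necessarily racemic), NBS brominates the silyl enol ether 10 at C4, and amidine-catalysed enolisation equilibrates the C4 epimers (11 ⇌ 12) towards 12, the epimer with equatorial bromine cis to C7, which is expected to be favoured because ring A puckers so that the C1 methyl leans away from the pseudo-axial C10–H and towards the hydrogen-free sp2 C8, placing C7 in the pseudo-equatorial site that is 1,3-cis to an equatorial C4 substituent.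

**Step 6**
Reactants: 12 (4S*,6S*)-4,8-dibromo-1,5,5,9-tetramethylspiro[5.5]undeca-1,8-dien-3-one (racemic)
Product: 13 (3S,4S,6S)-4,8-dibromo-1,5,5,9-tetramethylspiro[5.5]undeca-1,8-dien-3-ol (target)
Conditions: (R)-1-methyl-3,3-diphenyltetrahydro-1H,3H-pyrrolo[1,2-c][1,3,2]oxazaborole (30 mol%), catecholborane (1.2 equiv), toluene, −78 → −40 °C; MeOH, pH 7 buffer; separation of the diastereomeric alcohols on SiO2
Reagents that add atoms: none
Why: Corey–Bakshi–Shibata reduction run as a catalyst-controlled divergent reaction on the racemate: with the CHBr–CMe2 side acting as the large group, the R-configured oxazaborolidine delivers hydride to the Re face of C3 in both enantiomers of 12, so (4S,6S)-12 gives the trans-bromohydrin 13 (3S, hydride syn to Br) while (4R,6R)-12 gives a cis-bromohydrin diastereomer that is removed on silica, which sets C3 and the absolute configuration together (yield ceiling 50%; the trans fraction can only arise from the wanted enantiomer).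

**Compound list**
1 | 3,5-dimethylanisole (1-methoxy-3,5-dimethylbenzene) | COc1cc(C)cc(C)c1 | starting material
2 | 4-bromo-3,5-dimethylanisole (2-bromo-5-methoxy-1,3-dimethylbenzene) | COc1cc(C)c(Br)c(C)c1 | intermediate
3 | 4-bromo-2-methylbut-1-ene | C=C(C)CCBr | starting material
4 | (4-methoxy-2,6-dimethylphenyl)magnesium bromide | COc1cc(C)c([Mg]Br)c(C)c1 | intermediate
5 | 5-methoxy-1,3-dimethyl-2-(3-methylbut-3-en-1-yl)benzene | COc1cc(C)c(CCC(C)=C)c(C)c1 | intermediate
6 | 2-[2-(2,2-dibromo-1-methylcyclopropyl)ethyl]-5-methoxy-1,3-dimethylbenzene (racemic) | COc1cc(C)c(CCC2(C)CC2(Br)Br)c(C)c1 | intermediate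
7 | 2-bromoallyl cation: 2-bromo-5-(4-methoxy-2,6-dimethylphenyl)-3-methylpent-1-en-3-ylium tetrafluoroborate | COc1cc(C)c(CC[C+](C)C(Br)=C)c(C)c1.F[B-](F)(F)F | intermediate
8 | spiro oxocarbenium ion: (8-bromo-1,5,9-trimethylspiro[5.5]undeca-1,4,8-trien-3-ylidene)(methyl)oxonium tetrafluoroborate | C[O+]=C1C=C(C)C2(CCC(C)=C(Br)C2)C(C)=C1.F[B-](F)(F)F | intermediate
9 | 8-bromo-1,5,9-trimethylspiro[5.5]undeca-1,4,8-trien-3-one (achiral) | CC1=CC(=O)C=C(C)C12CCC(C)=C(Br)C2 | intermediate
10 | [(8-bromo-1,5,5,9-tetramethylspiro[5.5]undeca-1,3,8-trien-3-yl)oxy]trimethylsilane (racemic) | CC1=CC(O[Si](C)(C)C)=CC(C)(C)[C@]12CCC(C)=C(Br)C2 | intermediate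
11 | (4R*,6S*)-4,8-dibromo-1,5,5,9-tetramethylspiro[5.5]undeca-1,8-dien-3-one (racemic, Br trans to C7) | CC1=CC(=O)[C@H](Br)C(C)(C)[C@]12CCC(C)=C(Br)C2 | intermediate
12 | (4S*,6S*)-4,8-dibromo-1,5,5,9-tetramethylspiro[5.5]undeca-1,8-dien-3-one (racemic, Br cis to C7) | CC1=CC(=O)[C@@H](Br)C(C)(C)[C@]12CCC(C)=C(Br)C2 | intermediate
13 | (3S,4S,6S)-4,8-dibromo-1,5,5,9-tetramethylspiro[5.5]undeca-1,8-dien-3-ol | CC1=C[C@H](O)[C@@H](Br)C(C)(C)[C@]12CCC(C)=C(Br)C2 | target

**Totals**
Total step count: 6. Longest linear sequence: 6 steps (1 → 13).

**Steps most likely to fail**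

1. Step 4 (silver-triggered dearomative ipso-cyclisation). The tertiary allyl cation may lose a proton to give 2-bromo-1,3-dienes, be captured by solvent, or form mainly with the tether turned outward. The fallback sets out from 6 and comes back at 9. MeLi (Et2O, −78 → 0 °C, carbenoid rearrangement of the Doering–LaFlamme type) converts 6 into the allene 5-methoxy-1,3-dimethyl-2-(3-methylpenta-3,4-dien-1-yl)benzene F1. NBS in CH2Cl2/(CF3)2CHOH at −40 °C then puts a bromonium ion on the terminal C=C of the allene, the ipso carbon closes onto the CH2 terminus in the same six-membered mode (Br ends on the central carbon), and aqueous NaHCO3 hydrolysis of the resulting cation of 8 gives 9. The electrophile is here built on an allene by an external bromonium source, so the cation-geometry problem of the cyclopropane opening disappears.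

2. Step 5 (methyl addition next to the quaternary spiro carbon; C4 epimer ratio). The cuprate may be too bulky for the β-carbon flanked by C6; the C4 ratio after equilibration is the second uncertainty and is checked on 12 by NOE (H4 to H7) before step 6. The fallback sets out from 9 and comes back at 10. Dimethylsulfoxonium methylide (trimethylsulfoxonium iodide, NaH, DMSO, 50 °C, Corey–Chaykovsky) cyclopropanates one enone arm to give 3'-bromo-4,4',6-trimethylspiro[bicyclo[4.1.0]hept-3-ene-5,1'-cyclohex-3'-en]-2-one F2. Samarium diiodide (SmI2, THF/DMPU, t-BuOH, −78 °C) cleaves the exocyclic cyclopropane bond through the ketyl and unveils the second C5 methyl, giving racemic 8-bromo-1,5,5,9-tetramethylspiro[5.5]undeca-1,8-dien-3-one F3. LiN(SiMe3)2 with Me3SiCl (THF, −78 °C) silylates the C4 enolate to 10, where the route resumes with NBS.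

3. Step 6 (reduction of the wanted enantiomer against its substrate bias). Hydride must enter syn to the equatorial Br and the axial C5 methyl, so for (4S,6S)-12 the catalyst works in the mismatched sense and the trans fraction may be small. The fallback sets out from 12 and comes back at 13. The S-configured catalyst [(S)-1-methyl-3,3-diphenyltetrahydro-1H,3H-pyrrolo[1,2-c][1,3,2]oxazaborole, 20 mol%] with 0.55 equiv catecholborane reduces only (4S,6S)-12, now in the matched sense (hydride anti to Br), to the cis-bromohydrin (3R,4S,6S)-4,8-dibromo-1,5,5,9-tetramethylspiro[5.5]undeca-1,8-dien-3-ol F4, which is separated from unreacted (4R,6R)-12. Mitsunobu inversion with chloroacetic acid (PPh3, diisopropyl azodicarboxylate, toluene, 0 °C) gives (3S,4S,6S)-4,8-dibromo-1,5,5,9-tetramethylspiro[5.5]undeca-1,8-dien-3-yl 2-chloroacetate F5, and NH3 in MeOH at 0 °C removes the chloroacetyl group to give 13.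

**Further compounds**
F1 | step 4 | 5-methoxy-1,3-dimethyl-2-(3-methylpenta-3,4-dien-1-yl)benzene | COc1cc(C)c(CCC(C)=C=C)c(C)c1
F2 | step 5 | 3'-bromo-4,4',6-trimethylspiro[bicyclo[4.1.0]hept-3-ene-5,1'-cyclohex-3'-en]-2-one (racemic, mixture of cyclopropane diastereomers) | CC1=CC(=O)C2CC2(C)C13CCC(C)=C(Br)C3
F3 | step 5 | 8-bromo-1,5,5,9-tetramethylspiro[5.5]undeca-1,8-dien-3-one (racemic) | CC1=CC(=O)CC(C)(C)[C@]12CCC(C)=C(Br)C2
F4 | step 6 | (3R,4S,6S)-4,8-dibromo-1,5,5,9-tetramethylspiro[5.5]undeca-1,8-dien-3-ol | CC1=C[C@@H](O)[C@@H](Br)C(C)(C)[C@]12CCC(C)=C(Br)C2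
F5 | step 6 | (3S,4S,6S)-4,8-dibromo-1,5,5,9-tetramethylspiro[5.5]undeca-1,8-dien-3-yl 2-chloroacetate | CC1=C[C@H](OC(=O)CCl)[C@@H](Br)C(C)(C)[C@]12CCC(C)=C(Br)C2
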